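Conventions: chroman numbering (O1, C2, C3, C4, C4a, C5–C8, C8a) is used for atoms throughout. Ring A is the benzo ring of the chroman and ring B the catechol ring. MOM = methoxymethyl, TES = triethylsilyl.

Remark on the chemistry: Grignard reagent 13 is taken as the commercial THF solution; it can equally be made from 1-bromo-2-methylprop-1-ene and magnesium.

## Analysis of the target

Target 23 is a 2,2-dimethylchroman-3-ol. Ring A carries, in unbroken sequence, the pyran carbon C4 on C4a, a 2-(3,4-dihydroxyphenyl)ethyl chain on C5, a prenyl group on C6, a free hydroxyl on C7, hydrogen on C8 and the ring oxygen O1 on C8a. C3 is the only stereocentre and is R; it lies between the quaternary C2 and the benzylic methylene C4, so there is no second stereocentre to relay from and its configuration has to come from a reagent or catalyst. The sensitive groups are the catechol of ring B (oxidation, base), the C7 phenol next to the prenyl alkene (acid-promoted ring closure to a second chroman), and the trisubstituted alkene itself, which rules out late hydrogenation and non-selective oxidants. The first difficulty is the contiguous pattern C4a–C5–C6–C7–C8a: it derives from a 5-alkylresorcinol in which the two positions ortho to the chain must receive different carbon groups and the two oxygens must be told apart. The second is the absolute configuration at an isolated carbinol. The strategy rests on C3 being adjacent to benzylic C4 inside a 2,2-dimethylpyran. Unsaturation between C3 and C4 gives a 2,2-dimethyl-2H-chromene, a cis alkene conjugated to ring A with a gem-dimethyl group at one end, which is the alkene type that manganese salen catalysts epoxidise with the highest face selectivity. The benzylic C4–O bond of the resulting oxirane can then be removed by hydride, leaving only the C3 oxygen.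

## Retrosynthetic reasoning

23 ⇐ 22. The three aryl MOM ethers and the C3 TES ether are removed together in one mild acid step. Acetals are chosen on the phenols because they survive bases, hydride, organolithiums and buffered oxidant, and because an ortho acetal stabilises the aryllithium needed later, where an aryl silyl ether would migrate from oxygen to carbon.

22 ⇐ 19 (through 20 and 21). The C6–CH2 bond of the prenyl group is cut. C6 lies between the C5 chain and the C7 oxygen and cannot be reached selectively by substitution or directed metalation, since C8 between the two oxygens would react first. A bromine placed there early gives a specific handle: bromine–lithium exchange, transfer to copper and allylic substitution. Bringing the prenyl group in last also keeps its alkene away from the oxidation. 19 ⇐ 18 is a silylation that masks the C3 hydroxyl during the organometallic step.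

18 ⇐ 17. The C4–H bond is traced back to a C4–O bond. Hydride must attack the benzylic oxirane carbon C4 and not C3, which is flanked by the quaternary C2; C3 keeps its oxygen and its configuration.

17 ⇐ 16. The C3–O and C4–O bonds are cut together, back to the C3=C4 alkene of chromene 16. This is the only point where chirality is introduced. The disconnection is placed here because 16 is achiral and easily assembled, it contains a single alkene, and it belongs to the substrate class for which catalytic asymmetric epoxidation is most dependable. The forward reaction must distinguish the two faces of the alkene and must not damage the electron-rich rings.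

16 ⇐ 12 + 13 (through 14 and 15). The pyran ring is opened at O1–C2 and C3–C4. Addition of the alkenyl Grignard reagent 13 to the formyl group of salicylaldehyde 12 makes C3–C4. Loss of water from diol 14 gives the ortho-quinone methide 15, whose oxa-6π electrocyclisation makes O1–C2. The formyl carbon fixes where the pyran is fused, so no regiochemical question arises on ring A.

12 ⇐ 11 ⇐ 8 (through 9 and 10). The formyl carbon is removed and replaced by bromine, and the free phenol is re-protected, which leads to the symmetrical dibromide 8. Because 8 is symmetrical, exchange of either bromine gives the same aryllithium 9; after formylation the remaining bromine is exactly the C6 handle. The forward sequence then needs only to free the one MOM ether that sits next to the new carbonyl group.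

8 ⇐ 7. Both C–Br bonds are cut. The two positions ortho to the chain on ring A are each ortho to one oxygen and para to the other, so electrophilic bromination should go there before it touches ring B or the hindered carbon between the two oxygens.

7 ⇐ 3 + 5 (through 6). The bond between ring B and the ethylene bridge is cut. A B-alkyl Suzuki–Miyaura coupling of the alkylborane 6 from styrene 3 with aryl bromide 5 gives the saturated two-carbon link directly, without a stilbene and without a hydrogenation. 3 ⇐ 2 ⇐ 1 and 5 ⇐ 4 are a methylenation and two acetal protections of commercial phenols.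

## Alternatives that were turned down

Alternative 1: The benzo ring itself is disconnected (C4a–C8a, C8–C8a and C6–C7). In the forward sense the cyclobutenone A2 would be heated with the silyloxyalkyne A3. Electrocyclic opening to a vinylketene, [2+2] addition to the alkyne, a second ring opening and 6π closure would give the resorcinol monosilyl ether A1. In its favour, A1 is formed with the C5 chain and a prenyl group on C4a in fixed positions, and with the two oxygens already differentiated (free hydroxyl on C8a, silyl ether on C7). On that point it is stronger than the chosen route, which has to free one of two acetals selectively. Against it, A1 carries hydrogen at both C6 and C8, so the C6 prenyl group is still missing and would have to be placed between the chain and the C7 oxygen in competition with C8. The prenyl group on C4a must still be turned into C4–C3–C2 by an asymmetric epoxidation of a trisubstituted alkene and a phenol opening that has to go 6-endo at the tertiary carbon rather than 5-exo. A2 is a heat-sensitive 3,4-disubstituted cyclobutenone that needs its own multistep preparation. The benzannulation therefore solves neither the stereocentre nor C6. The chosen strategy gives up the built-in oxygen differentiation but sets C3 on a ring that is already complete and fixes C6 with a halogen from the start.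

Alternative 2: The pyran ring is disconnected at C4–C4a and O1–C2, back to the aryl 1,1-dimethylpropargyl ether A5. Heating would cause a [3,3] shift onto C4a, a hydrogen shift to an ortho-quinone methide and oxa-6π closure to the chromene A4; the bromine on C8 blocks the other ortho position. In its favour, the cascade needs no reagent, its regiochemistry is enforced, and it avoids both the organometallic addition and the selective deprotection next to a carbonyl group. As a way of closing the pyran ring it is at least as good as the route chosen. Against it, A4 is again only a chromene, so C3 would have to be set by the same asymmetric oxidation. The bromine sits on C8, where the target has hydrogen, and must be removed, while C6 has hydrogen and no handle for the prenyl group. The tertiary propargyl ether has to be made on a phenol flanked by bromine after the two resorcinol oxygens have been differentiated. In the chosen route the halogen does constructive work twice (it makes the dibromide symmetrical for formylation and then marks C6), whereas here it is only a blocking group.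

Alternative 3: The C4–C4a bond is disconnected, back to the enantiopure epoxy ether A7. A cationic gold Lewis acid would activate the oxirane, C4a would attack its terminal carbon in the endo mode, and the chromanol A6 would form with C3 untouched. In its favour, the stereocentre is made on a small acyclic piece and is never at risk afterwards, and no labile benzylic oxirane is involved. In stereochemical certainty this plan is stronger than a face-selective reaction on a crowded chromene. Against it, the ether oxygen of A7 has two activated ortho carbons: the future C4a, shielded by the C5 chain, and the future C8, between the two oxygens and unhindered, so the arene may attack from the wrong carbon. A strongly Lewis-acidic medium has to be survived by four acetals and by ring B, the tertiary aryl ether next to an oxirane is hard to prepare, and A6 again lacks any substituent at C6. The chosen strategy locks the ring fusion through the formyl carbon and C6 through bromine, and accepts in exchange that the configuration depends on catalyst control.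

Key step: step 9

## Route

Step 1
Reactants: 1 3,5-dihydroxybenzaldehyde
Product: 2 3,5-bis(methoxymethoxy)benzaldehyde
Conditions: MOMCl (2.6 equiv), i-Pr2NEt (3.5 equiv), CH2Cl2, 0 °C → rt
Reagents that add atoms: chloromethyl methyl ether (MOMCl), COCCl
Why: O-alkylation of both phenols with an α-chloro ether (Williamson-type acetal protection); the aldehyde is untouched by the amine base.

Step 2
Reactants: 2 3,5-bis(methoxymethoxy)benzaldehyde
Product: 3 1-ethenyl-3,5-bis(methoxymethoxy)benzene
Conditions: Ph3PCH3Br (1.3 equiv), KOt-Bu (1.25 equiv), THF, 0 °C → rt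
Reagents that add atoms: methyltriphenylphosphonium bromide, C[P+](c1ccccc1)(c1ccccc1)c1ccccc1.[Br-]
Why: Wittig methylenation of an unhindered aromatic aldehyde; the acetals are stable to the ylide and the alkoxide.

Step 3
Reactants: 4 4-bromobenzene-1,2-diol
Product: 5 4-bromo-1,2-bis(methoxymethoxy)benzene
Conditions: MOMCl (2.6 equiv), i-Pr2NEt (3.5 equiv), CH2Cl2, 0 °C → rt
Reagents that add atoms: chloromethyl methyl ether (MOMCl), COCCl
Why: The same acetal protection as in step 1, applied to the catechol that becomes ring B; the aryl bromide is inert.

Step 4
Reactants: 3 1-ethenyl-3,5-bis(methoxymethoxy)benzene; 5 4-bromo-1,2-bis(methoxymethoxy)benzene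
Product: 7 4-{2-[3,5-bis(methoxymethoxy)phenyl]ethyl}-1,2-bis(methoxymethoxy)benzene, via alkylborane 6 (not isolated)
Conditions: 9-BBN (1.1 equiv), THF, 0 °C → rt; then 5, Pd(dppf)Cl2 (3 mol %), 3 M aq. NaOH, THF, 65 °C
Reagents that add atoms: none
Why: Anti-Markovnikov hydroboration of the styrene with 9-BBN places boron on the terminal carbon, and the B-alkyl Suzuki–Miyaura coupling of the resulting borane with the aryl bromide forms the aryl–CH2 bond. The bidentate phosphine suppresses β-hydride elimination, so the saturated bridge is obtained directly.

Step 5
Reactants: 7 4-{2-[3,5-bis(methoxymethoxy)phenyl]ethyl}-1,2-bis(methoxymethoxy)benzene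
Product: 8 2,4-dibromo-3-{2-[3,4-bis(methoxymethoxy)phenyl]ethyl}-1,5-bis(methoxymethoxy)benzene
Conditions: NBS (2.05 equiv), DMF, −20 → 0 °C, dark
Reagents that add atoms: N-bromosuccinimide, O=C1CCC(=O)N1Br
Why: Electrophilic aromatic bromination under ionic conditions. The two carbons of ring A next to the chain are each ortho to one acetal oxygen and para to the other and should stay more nucleophilic, even after the first bromine has entered, than any carbon of ring B, where every open position is activated by one oxygen only; the carbon between the two oxygens of ring A is the most hindered.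

Step 6
Reactants: 8 2,4-dibromo-3-{2-[3,4-bis(methoxymethoxy)phenyl]ethyl}-1,5-bis(methoxymethoxy)benzene
Product: 11 3-bromo-2-{2-[3,4-bis(methoxymethoxy)phenyl]ethyl}-4,6-bis(methoxymethoxy)benzaldehyde, via aryllithium 9 (not isolated), via lithium hemiaminolate 10 (not isolated)
Conditions: n-BuLi (1.05 equiv), THF, −78 °C; DMF (3 equiv), −78 → 0 °C; aq. NH4Cl
Reagents that add atoms: N,N-dimethylformamide, CN(C)C=O
Why: Bromine–lithium exchange followed by formylation with a formamide. The dibromide is symmetrical, so either bromine gives the same aryllithium, which is stabilised by the neighbouring acetal oxygen, and a second exchange on the already anionic ring is disfavoured; exchange is much faster than ortho-deprotonation of ring B at this temperature.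

Step 7
Reactants: 11 3-bromo-2-{2-[3,4-bis(methoxymethoxy)phenyl]ethyl}-4,6-bis(methoxymethoxy)benzaldehyde
Product: 12 3-bromo-2-{2-[3,4-bis(methoxymethoxy)phenyl]ethyl}-6-hydroxy-4-(methoxymethoxy)benzaldehyde
Conditions: 3 M aq. HCl, THF, rt, monitored and stopped when 11 is consumed
Reagents that add atoms: none
Why: Controlled acetal hydrolysis. The MOM ether ortho to the formyl group is the most labile of the four because the carbonyl oxygen assists departure of the phenol by hydrogen bonding and the product is a chelated salicylaldehyde; the other three acetals lack this assistance and should survive the short exposure.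

Step 8
Reactants: 12 3-bromo-2-{2-[3,4-bis(methoxymethoxy)phenyl]ethyl}-6-hydroxy-4-(methoxymethoxy)benzaldehyde; 13 2-methylprop-1-enylmagnesium bromide
Product: 16 6-bromo-5-{2-[3,4-bis(methoxymethoxy)phenyl]ethyl}-7-(methoxymethoxy)-2,2-dimethyl-2H-chromene, via allylic diol 14 (not isolated), via ortho-quinone methide 15 (not isolated)
Conditions: 13 (3 equiv), THF, 0 °C → rt; then AcOH (excess), 50 °C
Reagents that add atoms: none
Why: Grignard addition to the salicylaldehyde (the first equivalent is consumed by the phenol) gives a benzylic, allylic carbinol that is activated by the ortho hydroxyl and the para acetal oxygen. Mild acid removes water to the ortho-quinone methide, which closes by oxa-6π electrocyclisation to the 2,2-dimethyl-2H-chromene, the established route from salicylaldehydes and alkenyl Grignard reagents; acetic acid in THF is too weak to cleave aryl MOM ethers.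

Step 9
Reactants: 16 6-bromo-5-{2-[3,4-bis(methoxymethoxy)phenyl]ethyl}-7-(methoxymethoxy)-2,2-dimethyl-2H-chromene
Product: 17 (3R,4R)-6-bromo-3,4-epoxy-5-{2-[3,4-bis(methoxymethoxy)phenyl]ethyl}-7-(methoxymethoxy)-2,2-dimethylchroman
Conditions: (R,R)-[N,N'-bis(3,5-di-tert-butylsalicylidene)cyclohexane-1,2-diaminato]MnCl (5 mol %), 4-phenylpyridine N-oxide (0.2 equiv), aq. NaOCl buffered to pH 11.3 (Na2HPO4/NaOH), CH2Cl2, 0 °C
Reagents that add atoms: sodium hypochlorite, [Na+].[O-]Cl
Why: Jacobsen–Katsuki epoxidation, the standard asymmetric oxygen transfer to 2,2-dimethyl-2H-chromenes: hypochlorite oxidises the trivalent manganese salen chloride to a pentavalent oxo-manganese species, which the cis C3=C4 alkene approaches side-on. The first C–O bond should form at C3, leaving a radical at benzylic C4 stabilised by ring A, and collapse of this radical onto the manganese-bound oxygen closes the oxirane (a three-membered ring made by stepwise [2+1] oxygen-atom transfer, its fusion necessarily cis because C3 and C4 are held in the pyran). Both new stereocentres, C3 and C4, are set together by the enantioface choice of the catalyst; the (R,R)-diamine backbone and the tert-butyl groups of the ligand are expected to deliver oxygen to the face that gives the (3R,4R) oxide, as with other 2,2-dimethylchromenes. The selectivity required is enantioface selectivity at one alkene, and the substrate secures it through the cis geometry, conjugation with the arene and the gem-dimethyl group at C2, which differentiates the two alkene ends. Chemoselectivity is secured because 16 has no other alkene (C6 carries bromine, not yet the prenyl group) and the aryl ethers and acetals are inert to buffered hypochlorite. Since C4 of 17 is para to the C7 oxygen and ortho to O1, the oxirane ionises easily; the basic two-phase medium, an acid-free work-up and immediate use of crude 17 in step 10 are meant to keep it intact. The C4–O bond made here is sacrificial and serves only to bring oxygen to C3 under catalyst control.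

Step 10
Reactants: 17 (3R,4R)-6-bromo-3,4-epoxy-5-{2-[3,4-bis(methoxymethoxy)phenyl]ethyl}-7-(methoxymethoxy)-2,2-dimethylchroman
Product: 18 (3R)-6-bromo-5-{2-[3,4-bis(methoxymethoxy)phenyl]ethyl}-7-(methoxymethoxy)-2,2-dimethylchroman-3-ol
Conditions: LiAlH4 (1.5 equiv), THF, 0 °C; then H2O
Reagents that add atoms: none
Why: Reductive epoxide opening by nucleophilic hydride; attack goes to the benzylic, electronically activated C4 and not to C3, which is shielded by the quaternary C2. C3 keeps its oxygen and its R configuration while the C4 stereocentre disappears; the aryl bromide and the acetals are stable to LiAlH4 at 0 °C.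

Step 11
Reactants: 18 (3R)-6-bromo-5-{2-[3,4-bis(methoxymethoxy)phenyl]ethyl}-7-(methoxymethoxy)-2,2-dimethylchroman-3-ol
Product: 19 (3R)-6-bromo-5-{2-[3,4-bis(methoxymethoxy)phenyl]ethyl}-7-(methoxymethoxy)-2,2-dimethyl-3-(triethylsilyloxy)chroman
Conditions: Et3SiCl (2 equiv), imidazole (4 equiv), DMAP (cat.), DMF, rt
Reagents that add atoms: chlorotriethylsilane, CC[Si](Cl)(CC)CC
Why: Silylation of the secondary alcohol; the small triethylsilyl group can be put on next to the quaternary carbon, removes the acidic proton before the organolithium step and falls off later under the same acid that cleaves the acetals.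

Step 12
Reactants: 19 (3R)-6-bromo-5-{2-[3,4-bis(methoxymethoxy)phenyl]ethyl}-7-(methoxymethoxy)-2,2-dimethyl-3-(triethylsilyloxy)chroman
Product: 22 (3R)-5-{2-[3,4-bis(methoxymethoxy)phenyl]ethyl}-7-(methoxymethoxy)-2,2-dimethyl-6-(3-methylbut-2-enyl)-3-(triethylsilyloxy)chroman, via aryllithium 20 (not isolated), via arylcopper 21 (not isolated)
Conditions: t-BuLi (2.1 equiv), THF, −78 °C; CuBr·SMe2 (1.2 equiv), −78 → −40 °C; prenyl bromide (2 equiv), −78 → 0 °C
Reagents that add atoms: 1-bromo-3-methylbut-2-ene (prenyl bromide), CC(C)=CCBr
Why: Bromine–lithium exchange gives an aryllithium held by the ortho acetal oxygen; transmetalation to monovalent copper and allylic substitution on prenyl bromide at its primary carbon is the usual way to prenylate MOM-protected phenols at the ortho position. The stereocentre is remote and not involved.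

Step 13
Reactants: 22 (3R)-5-{2-[3,4-bis(methoxymethoxy)phenyl]ethyl}-7-(methoxymethoxy)-2,2-dimethyl-6-(3-methylbut-2-enyl)-3-(triethylsilyloxy)chroman
Product: 23 (3R)-5-[2-(3,4-dihydroxyphenyl)ethyl]-2,2-dimethyl-6-(3-methylbut-2-enyl)chroman-3,7-diol
Conditions: 3 M aq. HCl–MeOH (1:5), degassed, argon, rt → 40 °C
Reagents that add atoms: none
Why: Acid-catalysed acetal exchange removes the three aryl MOM groups and solvolyses the silyl ether in the same operation; dilute acid at or near room temperature is the usual way to free prenylated phenols without adding the phenol to the alkene. C3 is a non-benzylic secondary carbinol and cannot ionise under these conditions, so its configuration is retained.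

## Compound list

1 | 3,5-dihydroxybenzaldehyde | O=Cc1cc(O)cc(O)c1 | starting material
2 | 3,5-bis(methoxymethoxy)benzaldehyde | O=Cc1cc(OCOC)cc(OCOC)c1 | intermediate
3 | 1-ethenyl-3,5-bis(methoxymethoxy)benzene | C=Cc1cc(OCOC)cc(OCOC)c1 | intermediate
4 | 4-bromobenzene-1,2-diol | Oc1ccc(Br)cc1O | starting material
5 | 4-bromo-1,2-bis(methoxymethoxy)benzene | COCOc1ccc(Br)cc1OCOC | intermediate
6 | 9-{2-[3,5-bis(methoxymethoxy)phenyl]ethyl}-9-borabicyclo[3.3.1]nonane | COCOc1cc(CCB2C3CCCC2CCC3)cc(OCOC)c1 | intermediate
7 | 4-{2-[3,5-bis(methoxymethoxy)phenyl]ethyl}-1,2-bis(methoxymethoxy)benzene | COCOc1cc(CCc2ccc(OCOC)c(OCOC)c2)cc(OCOC)c1 | intermediate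
8 | 2,4-dibromo-3-{2-[3,4-bis(methoxymethoxy)phenyl]ethyl}-1,5-bis(methoxymethoxy)benzene (both bromines flank the chain) | COCOc1cc(OCOC)c(Br)c(CCc2ccc(OCOC)c(OCOC)c2)c1Br | intermediate
9 | (3-bromo-2-{2-[3,4-bis(methoxymethoxy)phenyl]ethyl}-4,6-bis(methoxymethoxy)phenyl)lithium | [Li]c1c(OCOC)cc(OCOC)c(Br)c1CCc1ccc(OCOC)c(OCOC)c1 | intermediate
10 | lithium (3-bromo-2-{2-[3,4-bis(methoxymethoxy)phenyl]ethyl}-4,6-bis(methoxymethoxy)phenyl)(dimethylamino)methanolate (racemic) | [Li]OC(N(C)C)c1c(OCOC)cc(OCOC)c(Br)c1CCc1ccc(OCOC)c(OCOC)c1 | intermediate
11 | 3-bromo-2-{2-[3,4-bis(methoxymethoxy)phenyl]ethyl}-4,6-bis(methoxymethoxy)benzaldehyde | O=Cc1c(OCOC)cc(OCOC)c(Br)c1CCc1ccc(OCOC)c(OCOC)c1 | intermediate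
12 | 3-bromo-2-{2-[3,4-bis(methoxymethoxy)phenyl]ethyl}-6-hydroxy-4-(methoxymethoxy)benzaldehyde | O=Cc1c(O)cc(OCOC)c(Br)c1CCc1ccc(OCOC)c(OCOC)c1 | intermediate
13 | 2-methylprop-1-enylmagnesium bromide | CC(C)=C[Mg]Br | starting material
14 | 4-bromo-3-{2-[3,4-bis(methoxymethoxy)phenyl]ethyl}-2-(1-hydroxy-3-methylbut-2-enyl)-5-(methoxymethoxy)phenol (racemic) | CC(C)=CC(O)c1c(O)cc(OCOC)c(Br)c1CCc1ccc(OCOC)c(OCOC)c1 | intermediate
15 | 4-bromo-5-{2-[3,4-bis(methoxymethoxy)phenyl]ethyl}-3-(methoxymethoxy)-6-(3-methylbut-2-enylidene)cyclohexa-2,4-dien-1-one | CC(C)=CC=C1C(=O)C=C(OCOC)C(Br)=C1CCc1ccc(OCOC)c(OCOC)c1 | intermediate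
16 | 6-bromo-5-{2-[3,4-bis(methoxymethoxy)phenyl]ethyl}-7-(methoxymethoxy)-2,2-dimethyl-2H-chromene | COCOc1cc2OC(C)(C)C=Cc2c(CCc2ccc(OCOC)c(OCOC)c2)c1Br | intermediate
17 | (3R,4R)-6-bromo-3,4-epoxy-5-{2-[3,4-bis(methoxymethoxy)phenyl]ethyl}-7-(methoxymethoxy)-2,2-dimethylchroman | COCOc1cc2c(c(CCc3ccc(OCOC)c(OCOC)c3)c1Br)[C@H]1O[C@H]1C(C)(C)O2 | intermediate
18 | (3R)-6-bromo-5-{2-[3,4-bis(methoxymethoxy)phenyl]ethyl}-7-(methoxymethoxy)-2,2-dimethylchroman-3-ol | COCOc1cc2c(c(CCc3ccc(OCOC)c(OCOC)c3)c1Br)C[C@@H](O)C(C)(C)O2 | intermediate
19 | (3R)-6-bromo-5-{2-[3,4-bis(methoxymethoxy)phenyl]ethyl}-7-(methoxymethoxy)-2,2-dimethyl-3-(triethylsilyloxy)chroman | COCOc1cc2c(c(CCc3ccc(OCOC)c(OCOC)c3)c1Br)C[C@@H](O[Si](CC)(CC)CC)C(C)(C)O2 | intermediate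
20 | [(3R)-5-{2-[3,4-bis(methoxymethoxy)phenyl]ethyl}-7-(methoxymethoxy)-2,2-dimethyl-3-(triethylsilyloxy)chroman-6-yl]lithium | COCOc1cc2c(c(CCc3ccc(OCOC)c(OCOC)c3)c1[Li])C[C@@H](O[Si](CC)(CC)CC)C(C)(C)O2 | intermediate
21 | [(3R)-5-{2-[3,4-bis(methoxymethoxy)phenyl]ethyl}-7-(methoxymethoxy)-2,2-dimethyl-3-(triethylsilyloxy)chroman-6-yl]copper | COCOc1cc2c(c(CCc3ccc(OCOC)c(OCOC)c3)c1[Cu])C[C@@H](O[Si](CC)(CC)CC)C(C)(C)O2 | intermediate
22 | (3R)-5-{2-[3,4-bis(methoxymethoxy)phenyl]ethyl}-7-(methoxymethoxy)-2,2-dimethyl-6-(3-methylbut-2-enyl)-3-(triethylsilyloxy)chroman | COCOc1cc2c(c(CCc3ccc(OCOC)c(OCOC)c3)c1CC=C(C)C)C[C@@H](O[Si](CC)(CC)CC)C(C)(C)O2 | intermediate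
23 | (3R)-5-[2-(3,4-dihydroxyphenyl)ethyl]-2,2-dimethyl-6-(3-methylbut-2-enyl)chroman-3,7-diol | CC(C)=CCc1c(O)cc2c(c1CCc1ccc(O)c(O)c1)C[C@@H](O)C(C)(C)O2 | target

## Step count and least certain steps

Total: 13 steps. Longest linear sequence: 12 steps (from 1 to 23 through steps 1, 2 and 4 to 13); step 3 is the only side branch.

Step 9 (key step). Two processes are most likely to go wrong. The first is loss of enantioface discrimination, because the C5 chain lies peri to C4 and may disturb the side-on approach that the catalyst relies on. The second is solvolytic opening or hydride-shift rearrangement of the oxirane, which is unusually prone to ionise at C4 under the donation of O1 and the C7 oxygen. Fallback: from 16, epoxidation with dimethyldioxirane in acetone at −20 °C would give the racemic cis-epoxide F1, whose lability is then put to use. A catalytic Lewis acid (ZnI2, CH2Cl2) should isomerise it by 1,2-hydride shift (Meinwald rearrangement) to the chroman-3-one F2. Corey–Bakshi–Shibata reduction with (S)-2-methyl-CBS-oxazaborolidine and BH3·SMe2, the quaternary C2 acting as the large group, is expected to give the 3R alcohol, and the route is rejoined at 18.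

Step 7. The risk is loss of site selectivity in the acetal hydrolysis: the MOM ether para to the formyl group and the two on ring B may be cleaved at a rate not far below that of the ortho one. Fallback: from 11, exhaustive acidic methanolysis (HCl, MeOH) would give the tetraphenol aldehyde F3. Treatment with MOMCl (3.1 equiv) and K2CO3 in acetone should then alkylate the three free hydroxyls, while the hydroxyl hydrogen-bonded to the formyl group stays unreacted, which returns the route to 12.

Step 5. The risk is loss of ring selectivity in the second bromination: once ring A carries one bromine, substitution on ring B para to one of its oxygens may begin to compete. Fallback: bromination is moved ahead of the coupling. From 2, NBS (2.2 equiv) would give 2,6-dibromo-3,5-bis(methoxymethoxy)benzaldehyde F4, and Wittig methylenation would give the dibromostyrene F5. Hydroboration with 9-BBN would give the alkylborane F6, which is coupled at room temperature (Pd(dppf)Cl2, aq. NaOH) with 4-iodo-1,2-bis(methoxymethoxy)benzene F7, made from 5 by bromine–lithium exchange and iodine quench. Zerovalent palladium inserts into the unhindered C–I bond much faster than into the doubly ortho-substituted C–Br bonds, and the route is rejoined at 8.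

Step 12. The risks are proton transfer to the hindered aryl anion from the benzylic C–H bonds beside it before it reaches copper, and allylic transposition in the substitution (bond formation through the tertiary terminus of the prenyl unit). Fallback: from 19, a Stille coupling with allyltributylstannane (Pd(P(t-Bu)3)2, CsF, dioxane, 80 °C) would give the 6-allyl compound F8 without any organolithium. Cross-metathesis with 2-methylbut-2-ene (second-generation Grubbs catalyst, CH2Cl2, 40 °C) then turns the allyl into the prenyl group with no regiochemical ambiguity and returns the route to 22.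

Step 13. The risks are acid-promoted addition of the freed C7 hydroxyl to the neighbouring prenyl alkene (ring closure to a second chroman) and air oxidation of the catechol once it is free. Fallback: from 22, Bu4NF in THF would remove the silyl group to give the tris-MOM chromanol F9. ZnBr2 with propane-1-thiol in CH2Cl2 at 0 °C then cleaves the aryl acetals within minutes by Lewis-acid activation and thiol capture of the methoxymethyl cation, without a Brønsted acid, to give 23.

## Further compounds

F1 | step 9 | rac-(3R*,4R*)-6-bromo-3,4-epoxy-5-{2-[3,4-bis(methoxymethoxy)phenyl]ethyl}-7-(methoxymethoxy)-2,2-dimethylchroman | COCOc1cc2c(c(CCc3ccc(OCOC)c(OCOC)c3)c1Br)C1OC1C(C)(C)O2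
F2 | step 9 | 6-bromo-5-{2-[3,4-bis(methoxymethoxy)phenyl]ethyl}-7-(methoxymethoxy)-2,2-dimethylchroman-3-one | COCOc1cc2c(c(CCc3ccc(OCOC)c(OCOC)c3)c1Br)CC(=O)C(C)(C)O2
F3 | step 7 | 3-bromo-2-[2-(3,4-dihydroxyphenyl)ethyl]-4,6-dihydroxybenzaldehyde | O=Cc1c(O)cc(O)c(Br)c1CCc1ccc(O)c(O)c1
F4 | step 5 | 2,6-dibromo-3,5-bis(methoxymethoxy)benzaldehyde | O=Cc1c(Br)c(OCOC)cc(OCOC)c1Br
F5 | step 5 | 2,4-dibromo-3-ethenyl-1,5-bis(methoxymethoxy)benzene | C=Cc1c(Br)c(OCOC)cc(OCOC)c1Br
F6 | step 5 | 9-{2-[2,6-dibromo-3,5-bis(methoxymethoxy)phenyl]ethyl}-9-borabicyclo[3.3.1]nonane | COCOc1cc(OCOC)c(Br)c(CCB2C3CCCC2CCC3)c1Br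
F7 | step 5 | 4-iodo-1,2-bis(methoxymethoxy)benzene | COCOc1ccc(I)cc1OCOC
F8 | step 12 | (3R)-5-{2-[3,4-bis(methoxymethoxy)phenyl]ethyl}-7-(methoxymethoxy)-2,2-dimethyl-6-(prop-2-enyl)-3-(triethylsilyloxy)chroman | COCOc1cc2c(c(CCc3ccc(OCOC)c(OCOC)c3)c1CC=C)C[C@@H](O[Si](CC)(CC)CC)C(C)(C)O2
F9 | step 13 | (3R)-5-{2-[3,4-bis(methoxymethoxy)phenyl]ethyl}-7-(methoxymethoxy)-2,2-dimethyl-6-(3-methylbut-2-enyl)chroman-3-ol | COCOc1cc2c(c(CCc3ccc(OCOC)c(OCOC)c3)c1CC=C(C)C)C[C@@H](O)C(C)(C)O2
A1 | alternative 1 | 3-{2-[3,4-bis(methoxymethoxy)phenyl]ethyl}-2-(3-methylbut-2-enyl)-5-(triisopropylsilyloxy)phenol | CC(C)=CCc1c(O)cc(O[Si](C(C)C)(C(C)C)C(C)C)cc1CCc1ccc(OCOC)c(OCOC)c1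
A2 | alternative 1 | 3-{2-[3,4-bis(methoxymethoxy)phenyl]ethyl}-4-(3-methylbut-2-enyl)cyclobut-2-en-1-one (racemic) | O=C1C=C(CCc2ccc(OCOC)c(OCOC)c2)C1CC=C(C)C
A3 | alternative 1 | ethynyloxy(triisopropyl)silane | C#CO[Si](C(C)C)(C(C)C)C(C)C
A4 | alternative 2 | 8-bromo-5-{2-[3,4-bis(tert-butyldimethylsilyloxy)phenyl]ethyl}-7-(methoxymethoxy)-2,2-dimethyl-2H-chromene | COCOc1cc(CCc2ccc(O[Si](C)(C)C(C)(C)C)c(O[Si](C)(C)C(C)(C)C)c2)c2C=CC(C)(C)Oc2c1Br
A5 | alternative 2 | 2-bromo-5-{2-[3,4-bis(tert-butyldimethylsilyloxy)phenyl]ethyl}-1-(methoxymethoxy)-3-[(2-methylbut-3-yn-2-yl)oxy]benzene | COCOc1cc(CCc2ccc(O[Si](C)(C)C(C)(C)C)c(O[Si](C)(C)C(C)(C)C)c2)cc(OC(C)(C)C#C)c1Br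
A6 | alternative 3 | (3R)-5-{2-[3,4-bis(methoxymethoxy)phenyl]ethyl}-7-(methoxymethoxy)-2,2-dimethylchroman-3-ol | COCOc1cc2c(c(CCc3ccc(OCOC)c(OCOC)c3)c1)C[C@@H](O)C(C)(C)O2
A7 | alternative 3 | (2R)-2-{2-[3-{2-[3,4-bis(methoxymethoxy)phenyl]ethyl}-5-(methoxymethoxy)phenoxy]propan-2-yl}oxirane | COCOc1cc(CCc2ccc(OCOC)c(OCOC)c2)cc(OC(C)(C)[C@H]2CO2)c1
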